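**Assumption:** irigenin has no stereocenters, so "single enantiomer" does not apply. The only selectivity issues are regiochemical, and the route is built around that.

## Retrosynthetic overview
1. Irigenin (**14**) is the global debenzylation product of the tri-O-benzyl isoflavone **13**.
2. **13** comes from a radical arylation that forms the C3–C1′ bond. An aryl radical from the arylBpin **12** adds to the α-carbon of the 2-hydroxyaryl enaminone **7**. Oxidation, then loss of HNMe₂ with phenol closure, builds the pyranone ring last.
3. Ring A: resorcinol → 2-methoxy-1,3-bis(benzyloxy)benzene → Ir C–H borylation/oxidation to the phenol → ortho-acetylation → enaminone.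
4. Ring B: catechol → veratrole → 2,3-dimethoxyphenol → benzyl ether → Ir C–H borylation at C5. The two aromatic rings are made separately and joined, then the C ring is closed.

## Forward route

**Step 1**
Reactants: **1** resorcinol
Product: **2** 1,3-bis(benzyloxy)benzene
Conditions: BnBr, K₂CO₃, acetone, reflux
Reagents that add atoms: benzyl bromide, BrCc1ccccc1
Why: Williamson O-alkylation protects both phenols as benzyl ethers, which are removable at the end.

**Step 2**
Reactants: **2**
Product: **3** 2,6-bis(benzyloxy)phenol
Conditions: n-BuLi, THF, 0 °C; then B(OMe)₃, –78 °C → rt; then 30% H₂O₂, aq. NaOH, 0 °C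
Reagents that add atoms: hydrogen peroxide, OO (source of the new phenolic O; B(OMe)₃, COB(OC)OC, is lost)
Why: directed ortho-metalation between the two OBn groups (the doubly activated C2), then borylation and oxidative deborylation, places oxygen at C2, which becomes C6-O of the chromone.

**Step 3**
Reactants: **3**
Product: **4** 1,3-bis(benzyloxy)-2-methoxybenzene
Conditions: MeI, K₂CO₃, DMF, rt
Reagents that add atoms: iodomethane, CI
Why: O-methylation of the hindered phenol installs the future 6-OMe.

**Step 4**
Reactants: **4**
Product: **5** 3,5-bis(benzyloxy)-4-methoxyphenol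
Conditions: [Ir(OMe)(cod)]₂ (1.5 mol%), dtbpy (3 mol%), B₂pin₂, THF, 80 °C; then H₂O₂, aq. NaOH, 0 °C → rt (one pot)
Reagents that add atoms: hydrogen peroxide, OO (B₂pin₂ only transiently)
Why: sterically controlled Ir-catalysed C–H borylation of a 1,2,3-trisubstituted arene goes to C5 (meta to both OBn, para to OMe). Oxidation of the C–B bond then gives the phenol that becomes C8a–O.

**Step 5**
Reactants: **5**
Product: **6** 1-[4,6-bis(benzyloxy)-2-hydroxy-5-methoxyphenyl]ethan-1-one
Conditions: AcOH, BF₃·OEt₂, 60 °C
Reagents that add atoms: acetic acid, CC(=O)O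
Why: BF₃-mediated Friedel–Crafts (Hoesch-type) C-acylation of the phloroglucinol-pattern phenol goes ortho to OH, and the two ortho sites are equivalent, so only one regioisomer forms.

**Step 6**
Reactants: **6**
Product: **7** (E)-1-[4,6-bis(benzyloxy)-2-hydroxy-5-methoxyphenyl]-3-(dimethylamino)prop-2-en-1-one
Conditions: DMF-DMA, toluene, 100 °C
Reagents that add atoms: N,N-dimethylformamide dimethyl acetal, COC(OC)N(C)C
Why: condensation of the methyl ketone with DMF-DMA gives the enaminone. The free 2′-OH stays chelated and sets which oxygen later closes the ring, so the 6-OMe regiochemistry is fixed.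

**Step 7**
Reactants: **8** catechol
Product: **9** 1,2-dimethoxybenzene (veratrole)
Conditions: MeI, K₂CO₃, acetone, reflux
Reagents that add atoms: iodomethane, CI
Why: double Williamson O-methylation.

**Step 8**
Reactants: **9**
Product: **10** 2,3-dimethoxyphenol
Conditions: n-BuLi, THF, 0 °C → rt; then B(OMe)₃, –78 °C → rt; then H₂O₂, AcOH or NaOH
Reagents that add atoms: hydrogen peroxide, OO
Why: OMe-directed ortho-lithiation at C3, borylation and oxidation gives the contiguous 1,2,3-trioxygenated pattern of ring B.

**Step 9**
Reactants: **10**
Product: **11** 1-(benzyloxy)-2,3-dimethoxybenzene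
Conditions: BnBr, K₂CO₃, acetone, reflux
Reagents that add atoms: benzyl bromide, BrCc1ccccc1
Why: benzylation masks the future 5′-OH so it survives the radical step.

**Step 10**
Reactants: **11**
Product: **12** 2-[3-(benzyloxy)-4,5-dimethoxyphenyl]-4,4,5,5-tetramethyl-1,3,2-dioxaborolane
Conditions: [Ir(OMe)(cod)]₂ (1.5 mol%), dtbpy (3 mol%), B₂pin₂, THF, 80 °C
Reagents that add atoms: bis(pinacolato)diboron, CC1(C)OB(OC1(C)C)B1OC(C)(C)C(C)(C)O1
Why: sterically controlled Ir borylation goes at C5, para to the central OMe, which is exactly the attachment point needed on ring B.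

**Step 11 (key radical step)**
Reactants: **7** enaminone and **12** arylBpin
Product: **13** 5,7-bis(benzyloxy)-3-[3-(benzyloxy)-4,5-dimethoxyphenyl]-6-methoxy-4H-chromen-4-one
Conditions: **12** (2.5 equiv), Mn(OAc)₃·2H₂O (3 equiv), AcOH/H₂O 10:1, 60 → 80 °C
Reagents that add atoms: none
Why: Proposed new method: Mn(III) oxidises the (hydrolysed) boronate to the electron-rich aryl radical, which adds to the nucleophilic α-carbon of the enaminone. This gives a captodative α-amino radical, which Mn(III) oxidises to the iminium; loss of H⁺ gives the α-aryl enaminone, and the chelated 2′-OH then undergoes acid-promoted oxa-Michael addition/HNMe₂ elimination to close the pyranone. The closest known reactions are Mn(OAc)₃ or persulfate radical arylation with arylboronic acids and Meerwein-type radical α-arylation of enamines/enaminones; no stereocenter is formed.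

**Step 12**
Reactants: **13**
Product: **14** irigenin
Conditions: H₂ (1 atm), 10% Pd/C, EtOAc/MeOH, rt, monitored to stop at the tri-phenol
Reagents that add atoms: none (hydrogen only; three toluene equivalents are lost)
Why: catalytic hydrogenolysis cleaves the three aryl benzyl ethers, while the aryl methyl ethers and the C2=C3 bond of the conjugated isoflavone survive short reaction times. The product is achiral.

## Compound list
(Reagents such as BnBr, MeI, B₂pin₂ and DMF-DMA are not numbered.)

| No. | Name | SMILES | Role |
|---|---|---|---|
| 1 | resorcinol | Oc1cccc(O)c1 | starting material |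
| 2 | 1,3-bis(benzyloxy)benzene | C(Oc1cccc(OCc2ccccc2)c1)c1ccccc1 | intermediate |
| 3 | 2,6-bis(benzyloxy)phenol | Oc1c(OCc2ccccc2)cccc1OCc1ccccc1 | intermediate |
| 4 | 1,3-bis(benzyloxy)-2-methoxybenzene | COc1c(OCc2ccccc2)cccc1OCc1ccccc1 | intermediate |
| 5 | 3,5-bis(benzyloxy)-4-methoxyphenol | COc1c(OCc2ccccc2)cc(O)cc1OCc1ccccc1 | intermediate |
| 6 | 1-[4,6-bis(benzyloxy)-2-hydroxy-5-methoxyphenyl]ethanone | CC(=O)c1c(O)cc(OCc2ccccc2)c(OC)c1OCc1ccccc1 | intermediate |
| 7 | (E)-enaminone of 6 | CN(C)/C=C/C(=O)c1c(O)cc(OCc2ccccc2)c(OC)c1OCc1ccccc1 | intermediate |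
| 8 | catechol | Oc1ccccc1O | starting material |
| 9 | veratrole | COc1ccccc1OC | intermediate |
| 10 | 2,3-dimethoxyphenol | COc1cccc(O)c1OC | intermediate |
| 11 | 1-(benzyloxy)-2,3-dimethoxybenzene | COc1cccc(OCc2ccccc2)c1OC | intermediate |
| 12 | 3-(benzyloxy)-4,5-dimethoxyphenyl-Bpin | COc1cc(B2OC(C)(C)C(C)(C)O2)cc(OCc2ccccc2)c1OC | intermediate |
| 13 | tri-O-benzyl irigenin | COc1cc(-c2coc3cc(OCc4ccccc4)c(OC)c(OCc4ccccc4)c3c2=O)cc(OCc2ccccc2)c1OC | intermediate |
| 14 | irigenin | COc1cc(-c2coc3cc(O)c(OC)c(O)c3c2=O)cc(O)c1OC | target |

**Total steps:** 12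
**Longest linear sequence:** 8 (resorcinol → 2 → 3 → 4 → 5 → 6 → 7 → 13 → 14)

## Three steps most likely to fail
1. **Step 11 (radical arylation).** Risks are over-oxidation of the electron-rich arylboron species and of the benzyl ethers, and poor Bpin activation. *Fallback (change of approach):* convert **7** to the 3-iodochromone (I₂, then ring closure), then use a Pd-catalysed Suzuki coupling with **12** in place of the radical coupling.
2. **Step 5 (BF₃/AcOH acylation).** Benzyl ether cleavage or migration under Lewis acid is possible. *Fallback:* O-acetylate **5** and use a Fries rearrangement (photo-Fries or Sc(OTf)₃), which avoids direct acid acylation of the arene.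
3. **Step 2 (lithiation of the bis-benzyl ether).** Competing [1,2]-Wittig rearrangement or benzylic metalation could lower the yield. *Fallback:* run the C2 lithiation/hydroxylation/methylation on the bis-MOM ether of resorcinol instead, then exchange MOM for benzyl (HCl/MeOH; BnBr).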